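**Retrosynthetic overview**

1. Cyclohexane numbering used below: C1 = CH bearing the oxane, C2 = CH2, C3 = CHCl, C4 = C(CH3)Br, C5 and C6 = CH2. Endgame: 17 ⇐ allylic chloride 16 (H–Br across C4=C5) ⇐ cis-allylic alcohol 15 ⇐ enone 14 ⇐ carvone-type enone 10, with a Wharton 1,3-carbonyl transposition moving the oxygen from C5 to C3.
2. Key disconnection: 10 ⇒ oxanyl enal 6 + tert-butyl 3-oxopentanoate 7. An amine-catalysed asymmetric [3+3] Michael/aldol condensation forms C1–C6 and C3–C4 in one operation and sets C1.
3. Enabling feature: in the cyclohexane ring, C1–C2–C3 are the β-carbon, α-carbon and carbonyl carbon of an enal (the heteroatom on C3 is the memory of the aldehyde). C6–C5–C4 are the α-CH2, C=O and α'-C(CH3) of an ethyl ketone. The vicinal C3/C4 heteroatom pair with the methyl on C4 is the footprint of the aldol C=C of a 2-methylcyclohex-2-enone.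
4. Ring order: oxane first (bromoetherification of (R)-linalool, step 1), cyclohexane second (step 4). The enal handle comes from the vinyl group by ozonolysis and Wittig olefination.
5. Stereocontrol: oxane C2 from the chiral pool; oxane C5 by anti bromoetherification with isomer separation; cyclohexane C1 by the catalyst; C3 (Luche reduction, then SN2 inversion) and C4 (axial bromine-atom transfer anti to chlorine) relayed from C1.

Key step: step 4

Assumption: enantiopure (R)-(−)-linalool, the formyl ylide 5 and tert-butyl 3-oxopentanoate 7 are bought; the oxane quaternary centre is carried unchanged from linalool.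

**Route**

Step 1
Reactants: 1 (R)-(−)-linalool
Product: 2 (3S,6R)-3-bromo-6-ethenyl-2,2,6-trimethyloxane
Conditions: TBCO, MeNO2, 0 °C to rt; chromatography
Reagents that add atoms: 2,4,4,6-tetrabromocyclohexa-2,5-dien-1-one (TBCO), O=C1C(Br)=CC(Br)(Br)C=C1Br
Why: Electrophilic bromoetherification: the bromonium ion of the trisubstituted alkene is captured in Markovnikov 6-endo fashion by the tertiary hydroxyl through a chair-like transition state, which puts Br anti to the new C–O bond (equatorial); because vinyl and methyl are of similar size, the wanted 3,6-trans isomer is expected in an amount comparable to its C3 epimer, alongside tetrahydrofuran regioisomers, and is separated by chromatography.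

Step 2
Reactants: 2 (3S,6R)-3-bromo-6-ethenyl-2,2,6-trimethyloxane
Product: 4 (2R,5S)-5-bromo-2,6,6-trimethyloxane-2-carbaldehyde, via secondary ozonide 3 (not isolated)
Conditions: O3, CH2Cl2, −78 °C; then PPh3, −78 °C to rt
Reagents that add atoms: ozone, [O-][O+]=O
Why: Ozonolysis with reductive work-up cleaves the only C=C to a non-epimerisable α-alkoxy aldehyde, the secondary bromide and the ether being inert.

Step 3
Reactants: 4 (2R,5S)-5-bromo-2,6,6-trimethyloxane-2-carbaldehyde; 5 (triphenylphosphoranylidene)acetaldehyde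
Product: 6 (2E)-3-[(2R,5S)-5-bromo-2,6,6-trimethyloxan-2-yl]prop-2-enal
Conditions: toluene, 80 °C
Reagents that add atoms: none
Why: Wittig olefination with the stabilised formyl ylide should give the (E)-enal without touching a stereocentre.

Step 4
Reactants: 6 (2E)-3-[(2R,5S)-5-bromo-2,6,6-trimethyloxan-2-yl]prop-2-enal; 7 tert-butyl 3-oxopentanoate
Product: 10 (5S)-5-[(2R,5S)-5-bromo-2,6,6-trimethyloxan-2-yl]-2-methylcyclohex-2-en-1-one, via Michael adduct keto aldehyde ester 8 (not isolated), via aldol hydroxy keto ester 9 (not isolated)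
Conditions: (R)-2-[diphenyl(trimethylsilyloxy)methyl]pyrrolidine (20 mol%), toluene, rt; then p-TsOH·H2O (30 mol%), toluene, 80 °C
Reagents that add atoms: none
Why: The secondary amine condenses with 6 to the (E)-iminium ion, the enol of 7 adds through its doubly activated carbon to the β-carbon (C1–C6 bond), and after hydrolysis the ethyl-ketone α'-carbon closes onto the freed aldehyde by intramolecular aldol addition (C3–C4 bond), so the aldehyde carbon of 6 becomes C3 and the ketone carbon of 7 becomes C5. The closest known reaction type is the diarylprolinol silyl ether-catalysed Michael/aldol condensation/decarboxylation of tert-butyl β-ketoesters with enals to 5-substituted cyclohex-2-enones. The cyclohexane ring closes in a 6-(enolendo)-exo-trig aldol step, the only strain-free option because closure through the doubly activated carbon would give a four-membered ring. The single new stereocentre that survives, cyclohexane C1, is set by the catalyst: the CPh2(OTMS) group blocks one face of the s-trans iminium ion and the (R)-catalyst is chosen so that attack on the open face leads to the (5S)-enone, the oxane centres being remote spectators, while the centres at the ester carbon, C3 and C4 in 8 and 9 are erased. The step needs 1,4- over 1,2-addition, which iminium activation and the soft stabilised nucleophile secure, and a conjugated outcome, which warm TsOH secures by dehydrating toward the trisubstituted C3=C4 enone while cleaving the tert-butyl ester with loss of isobutene and CO2. The β-carbon is flanked by a fully substituted carbon, so the addition is expected to be slow and is the main risk of the route.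

Step 5
Reactants: 10 (5S)-5-[(2R,5S)-5-bromo-2,6,6-trimethyloxan-2-yl]-2-methylcyclohex-2-en-1-one
Product: 11 (1S,4S,6S)-4-[(2R,5S)-5-bromo-2,6,6-trimethyloxan-2-yl]-1-methyl-7-oxabicyclo[4.1.0]heptan-2-one
Conditions: 30% H2O2, NaOH (aq., substoichiometric), MeOH, 0 °C
Reagents that add atoms: hydrogen peroxide, OO
Why: Weitz–Scheffer nucleophilic epoxidation: hydroperoxide adds axially anti to the ring substituent, giving the trans epoxide expected by analogy with carvone; both new centres are erased in steps 6 and 7, so the facial outcome does not affect the final configuration.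

Step 6
Reactants: 11 (1S,4S,6S)-4-[(2R,5S)-5-bromo-2,6,6-trimethyloxan-2-yl]-1-methyl-7-oxabicyclo[4.1.0]heptan-2-one
Product: 13 (1S,5R)-5-[(2R,5S)-5-bromo-2,6,6-trimethyloxan-2-yl]-2-methylcyclohex-2-en-1-ol, via epoxy hydrazone 12 (not isolated)
Conditions: N2H4·H2O, AcOH (cat.), MeOH, 0 °C to rt
Reagents that add atoms: none
Why: Wharton transposition: hydrazone formation, epoxide opening to the vinyl diazene and loss of N2 give the transposed allylic alcohol with the epoxide C–O bond retained (OH trans to the oxanyl group), so the oxygen now sits on C3 and C5 becomes an sp2 CH.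

Step 7
Reactants: 13 (1S,5R)-5-[(2R,5S)-5-bromo-2,6,6-trimethyloxan-2-yl]-2-methylcyclohex-2-en-1-ol
Product: 14 (5R)-5-[(2R,5S)-5-bromo-2,6,6-trimethyloxan-2-yl]-2-methylcyclohex-2-en-1-one
Conditions: Dess–Martin periodinane, CH2Cl2, 0 °C to rt
Reagents that add atoms: none
Why: Dess–Martin oxidation of the secondary allylic alcohol completes the 1,3-carbonyl transposition and clears the C3 centre so that it can be reset from C1 in step 8.

Step 8
Reactants: 14 (5R)-5-[(2R,5S)-5-bromo-2,6,6-trimethyloxan-2-yl]-2-methylcyclohex-2-en-1-one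
Product: 15 (1R,5R)-5-[(2R,5S)-5-bromo-2,6,6-trimethyloxan-2-yl]-2-methylcyclohex-2-en-1-ol
Conditions: NaBH4, CeCl3·7H2O, MeOH, −78 to −20 °C
Reagents that add atoms: none
Why: Luche 1,2-reduction: axial hydride delivery to the half-chair with the oxanyl group equatorial should give the cis (pseudo-equatorial) allylic alcohol, as in the reduction of carvone to cis-carveol, so C3 is relayed from C1.

Step 9
Reactants: 15 (1R,5R)-5-[(2R,5S)-5-bromo-2,6,6-trimethyloxan-2-yl]-2-methylcyclohex-2-en-1-ol
Product: 16 (2R,5S)-5-bromo-2-[(1R,5S)-5-chloro-4-methylcyclohex-3-en-1-yl]-2,6,6-trimethyloxane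
Conditions: PPh3, (Cl3C)2CO, CH2Cl2, −20 to 0 °C
Reagents that add atoms: hexachloroacetone, ClC(Cl)(Cl)C(=O)C(Cl)(Cl)Cl
Why: Appel-type chlorination: chloride displaces the alkoxyphosphonium group by SN2 with inversion, under conditions known to convert secondary allylic alcohols without allylic shift, giving the pseudo-axial C3 chloride trans to the oxanyl group.

Step 10
Reactants: 16 (2R,5S)-5-bromo-2-[(1R,5S)-5-chloro-4-methylcyclohex-3-en-1-yl]-2,6,6-trimethyloxane
Product: 17 deoxy isocaespitol, (2R,5S)-5-bromo-2-[(1R,3S,4S)-4-bromo-3-chloro-4-methylcyclohexyl]-2,6,6-trimethyloxane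
Conditions: Co(acac)2 (25 mol%), t-BuOOH, Et3SiH, TsBr, CH2Cl2/i-PrOH, 0 °C to rt, dark
Reagents that add atoms: 4-methylbenzenesulfonyl bromide (TsBr), Cc1ccc(cc1)S(=O)(=O)Br
Why: Mukaiyama-type hydrogen-atom-transfer Markovnikov hydrobromination: a cobalt hydride delivers H to the less substituted alkene carbon C5, and the tertiary C4 radical takes bromine from TsBr axially, anti to the neighbouring pseudo-axial C3–Cl, which should give the trans-diaxial bromochloride with the oxanyl group equatorial.

**Compound list**

1 | (R)-(−)-linalool, (3R)-3,7-dimethylocta-1,6-dien-3-ol | CC(C)=CCC[C@@](C)(O)C=C | starting material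
2 | (3S,6R)-3-bromo-6-ethenyl-2,2,6-trimethyloxane (Br trans to vinyl) | CC1(C)O[C@@](C)(C=C)CC[C@@H]1Br | intermediate
3 | 3-[(2R,5S)-5-bromo-2,6,6-trimethyloxan-2-yl]-1,2,4-trioxolane (secondary ozonide, not isolated) | CC1(C)O[C@@](C)(C2OCOO2)CC[C@@H]1Br | intermediate
4 | (2R,5S)-5-bromo-2,6,6-trimethyloxane-2-carbaldehyde | CC1(C)O[C@@](C)(C=O)CC[C@@H]1Br | intermediate
5 | (triphenylphosphoranylidene)acetaldehyde | O=CC=P(c1ccccc1)(c1ccccc1)c1ccccc1 | starting material
6 | (2E)-3-[(2R,5S)-5-bromo-2,6,6-trimethyloxan-2-yl]prop-2-enal | CC1(C)O[C@@](C)(/C=C/C=O)CC[C@@H]1Br | intermediate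
7 | tert-butyl 3-oxopentanoate | CCC(=O)CC(=O)OC(C)(C)C | starting material
8 | tert-butyl (3S)-3-[(2R,5S)-5-bromo-2,6,6-trimethyloxan-2-yl]-5-oxo-2-propanoylpentanoate (Michael adduct, epimers at C2, not isolated) | CC1(C)O[C@@](C)([C@@H](CC=O)C(C(=O)CC)C(=O)OC(C)(C)C)CC[C@@H]1Br | intermediate
9 | tert-butyl (6S)-6-[(2R,5S)-5-bromo-2,6,6-trimethyloxan-2-yl]-4-hydroxy-3-methyl-2-oxocyclohexane-1-carboxylate (aldol, isomer mixture at C1, C3, C4, not isolated) | CC1(C)O[C@@](C)([C@@H]2C(C(=O)OC(C)(C)C)C(=O)C(C)C(O)C2)CC[C@@H]1Br | intermediate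
10 | (5S)-5-[(2R,5S)-5-bromo-2,6,6-trimethyloxan-2-yl]-2-methylcyclohex-2-en-1-one | CC1(C)O[C@@](C)([C@@H]2CC(=O)C(C)=CC2)CC[C@@H]1Br | intermediate
11 | (1S,4S,6S)-4-[(2R,5S)-5-bromo-2,6,6-trimethyloxan-2-yl]-1-methyl-7-oxabicyclo[4.1.0]heptan-2-one (epoxide trans to the oxanyl group) | CC1(C)O[C@@](C)([C@@H]2CC(=O)[C@@]3(C)O[C@H]3C2)CC[C@@H]1Br | intermediate
12 | hydrazone of 11 (not isolated) | CC1(C)O[C@@](C)([C@@H]2CC(=NN)[C@@]3(C)O[C@H]3C2)CC[C@@H]1Br | intermediate
13 | (1S,5R)-5-[(2R,5S)-5-bromo-2,6,6-trimethyloxan-2-yl]-2-methylcyclohex-2-en-1-ol (OH trans to the oxanyl group) | CC1(C)O[C@@](C)([C@@H]2CC=C(C)[C@@H](O)C2)CC[C@@H]1Br | intermediate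
14 | (5R)-5-[(2R,5S)-5-bromo-2,6,6-trimethyloxan-2-yl]-2-methylcyclohex-2-en-1-one | CC1(C)O[C@@](C)([C@@H]2CC=C(C)C(=O)C2)CC[C@@H]1Br | intermediate
15 | (1R,5R)-5-[(2R,5S)-5-bromo-2,6,6-trimethyloxan-2-yl]-2-methylcyclohex-2-en-1-ol (OH cis to the oxanyl group) | CC1(C)O[C@@](C)([C@@H]2CC=C(C)[C@H](O)C2)CC[C@@H]1Br | intermediate
16 | (2R,5S)-5-bromo-2-[(1R,5S)-5-chloro-4-methylcyclohex-3-en-1-yl]-2,6,6-trimethyloxane | CC1(C)O[C@@](C)([C@@H]2CC=C(C)[C@@H](Cl)C2)CC[C@@H]1Br | intermediate
17 | deoxy isocaespitol, (2R,5S)-5-bromo-2-[(1R,3S,4S)-4-bromo-3-chloro-4-methylcyclohexyl]-2,6,6-trimethyloxane | CC1(C)O[C@@](C)([C@@H]2CC[C@](C)(Br)[C@@H](Cl)C2)CC[C@@H]1Br | target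

**Step count**

Total step count: 10. Longest linear sequence: 10 steps (1 to 17).

**Three steps most likely to fail**

Step 4 (key step). What may go wrong: slow or incomplete conjugate addition because the β-carbon of the iminium ion is flanked by a fully substituted carbon, erosion of facial selectivity, or diversion into 1,2-condensation. The fallback sets out from 6 (with 7) and comes back at 10. It drops iminium activation and catalyst control in favour of a classical base-mediated Michael/aldol annulation with separation of diastereomers. Catalytic DBU or K2CO3 in THF should add the small ketoester enolate to the free enal, giving 8 together with its epimer at the new ring carbon, tert-butyl (3R)-3-[(2R,5S)-5-bromo-2,6,6-trimethyloxan-2-yl]-5-oxo-2-propanoylpentanoate F1. These close to 9 and its epimer tert-butyl (6R)-6-[(2R,5S)-5-bromo-2,6,6-trimethyloxan-2-yl]-4-hydroxy-3-methyl-2-oxocyclohexane-1-carboxylate F2. The same TsOH treatment then gives 10 and (5R)-5-[(2R,5S)-5-bromo-2,6,6-trimethyloxan-2-yl]-2-methylcyclohex-2-en-1-one F3. Because the oxane centres are fixed, 10 and F3 are diastereomers and 10 is taken on after chromatography.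

Step 10. What may go wrong: poor facial selectivity in the bromine-atom transfer, loss of chlorine from the β-chloroalkyl radical, or simple reduction of the alkene. The fallback sets out from 16 and comes back at 17. It replaces the radical pathway by polar hydrobromination with anhydrous HBr in CH2Cl2 at low temperature. Protonation at C5 gives the tertiary C4 cation bridged by the neighbouring chlorine, and bromide opens it anti at C4 to the same trans-diaxial product. The risk to watch in this mode is ionisation and allylic shift of the chloride. This fallback makes no new compound (F0).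

Step 1. What may go wrong: poor diastereoselectivity at the bromine-bearing carbon and competing 5-exo closure, so that little of the wanted trans isomer is recovered. The fallback sets out from 1 and comes back at 4. It enlarges the substituent at the quaternary carbon before ring closure, so that the chair transition state has a clear equatorial preference.
- Hydroxyl-directed epoxidation of the vinyl group (VO(acac)2, t-BuOOH) should give (2R)-6-methyl-2-(oxiran-2-yl)hept-5-en-2-ol F4.
- Hydroxide opening at the terminal carbon gives (3R)-3,7-dimethyloct-6-ene-1,2,3-triol F5.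
- Kinetic acetalisation of the terminal diol (2-methoxypropene, PPTS, 0 °C) gives (2R)-2-(2,2-dimethyl-1,3-dioxolan-4-yl)-6-methylhept-5-en-2-ol F6.
- TBCO bromoetherification, now with a branched dioxolanyl group that should sit equatorial in preference to methyl, gives 4-[(2R,5S)-5-bromo-2,6,6-trimethyloxan-2-yl]-2,2-dimethyl-1,3-dioxolane F7.
- H5IO6 in EtOAc unmasks and cleaves the diol to aldehyde 4.

The configuration of the dioxolane carbon is irrelevant, since that carbon becomes the aldehyde carbon.

**Further compounds**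

F1 | step 4 | tert-butyl (3R)-3-[(2R,5S)-5-bromo-2,6,6-trimethyloxan-2-yl]-5-oxo-2-propanoylpentanoate | CC1(C)O[C@@](C)([C@H](CC=O)C(C(=O)CC)C(=O)OC(C)(C)C)CC[C@@H]1Br
F2 | step 4 | tert-butyl (6R)-6-[(2R,5S)-5-bromo-2,6,6-trimethyloxan-2-yl]-4-hydroxy-3-methyl-2-oxocyclohexane-1-carboxylate | CC1(C)O[C@@](C)([C@H]2C(C(=O)OC(C)(C)C)C(=O)C(C)C(O)C2)CC[C@@H]1Br
F3 | step 4 | (5R)-5-[(2R,5S)-5-bromo-2,6,6-trimethyloxan-2-yl]-2-methylcyclohex-2-en-1-one | CC1(C)O[C@@](C)([C@H]2CC(=O)C(C)=CC2)CC[C@@H]1Br
F0 | step 10 | none | none
F4 | step 1 | (2R)-6-methyl-2-(oxiran-2-yl)hept-5-en-2-ol | CC(C)=CCC[C@@](C)(O)C1CO1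
F5 | step 1 | (3R)-3,7-dimethyloct-6-ene-1,2,3-triol | CC(C)=CCC[C@@](C)(O)C(O)CO
F6 | step 1 | (2R)-2-(2,2-dimethyl-1,3-dioxolan-4-yl)-6-methylhept-5-en-2-ol | CC(C)=CCC[C@@](C)(O)C1COC(C)(C)O1
F7 | step 1 | 4-[(2R,5S)-5-bromo-2,6,6-trimethyloxan-2-yl]-2,2-dimethyl-1,3-dioxolane | CC1(C)O[C@@](C)(C2COC(C)(C)O2)CC[C@@H]1Br
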